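**Two questions.** Two questions stand for this flask, and two earlier runs, elm and alder, stand beside it.

| flask | starting material | reagent | remark | time |
|---|---|---|---|---|
| elm | 0.025 M | 3 equiv | run made earlier |  |
| alder | 0.10 M | 3 equiv | run made earlier |  |
| flask | 0.050 M | 3.00 equiv |  | 25 min |

| run | time / min | adduct / % | product / % |
|---|---|---|---|
| elm | 0.250 | 16 | 2 |
| elm | 0.500 | 23 | 7 |
| elm | 1.33 | 27 | 25 |
| elm | 2.50 | 18 | 48 |
| elm | 5.00 | 11 | 76 |
| elm | 12.0 | 1 | 94 |
| elm | 25.0 | 0 | 100 |
| alder | 0.250 | 46 | 6 |
| alder | 0.500 | 56 | 17 |
| alder | 1.33 | 37 | 50 |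
| alder | 2.50 | 18 | 75 |
| alder | 5.00 | 4 | 96 |
| alder | 12.0 | 0 | 101 |
| alder | 25.0 | 1 | 98 |

(scatter of a reading: 1.5 percentage points)

- when, up to 25 min, the flask holds most adduct
- the amount of adduct, in percent of the starting material charged, at that time

- product is meant together with its crystals
- solid, in amounts per volume of the solution: crystals
- reactions considered so far: starting material + reagent <-> adduct; adduct -> product; crystals <-> product

**Start rates.** I reckon in rates. The first elm reading shows 18.0 % of the starting material gone, which gives a making constant k_m of 0.794 min⁻¹ in elm. In alder, product rise over mean adduct gives a using constant k_u of 0.879 min⁻¹. Making is first order in reagent, so k_m scales with the reagent charged and reaches 1.59 min⁻¹ in this flask, faster than using. The make-to-use ratio Q, k_m at the charged reagent over k_u, is 1.81 for this flask.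

**Zero point.** At Q = 1 the constants are equal, and a chain with steady reagent and no way back peaks at 36.8 % of the charge. For any Q that chain peaks at Q^(1/(1−Q)), at ln Q/(k_m−k_u). For this flask that means 48.0 % at 0.834 min.

**The slowing.** Reagent is used and adduct falls back, so I read a kept share f, the read peak over the chain peak. Elm has Q = 0.903, chain 34.9 %, read 27 %, so f = 0.773. Alder has Q = 3.61, chain 61.2 %, read 56 %, so f = 0.916. This flask's concentration is their geometric mean, so I take f = 0.841 and commit to 40.4 % near 0.834 min.

**The result.** The forecast, whose using constant came out “about the same at both concentrations”, puts the peak at 0.85 min with 39 %. The flask peaks at 0.747 min with 41.2 %.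

    starting material + reagent ⇌ adduct (K = 22.0 M⁻¹, k = 0.196 M⁻¹ s⁻¹)
    adduct → product (k = 0.0138 s⁻¹)
    crystals ⇌ product, rate k3*(cs3 - [product]) while solid is left; crystals form when [product] > cs3 (solubility = 46.0 mM, k = 1.55 s⁻¹)

**Neighbour flask.** The neighbour flask has 0.12 M of starting material at the same equivalents, so Q = 4.33 and the chain peak is 64.4 %. Alder's kept share, from the nearest run, brings that to 59.0 %, and the neighbour flask gives 57.9 %.

Readings and results are simulated with made-up constants, noise included.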